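The O1–C2(H)–C(=CH2) array of the dihydrofuran ring, next to the C3 ester, is the form a 2,2-dimethylchroman-3-yl cation takes once its ring oxygen has shifted from the gem-dimethyl carbon to C3; the furan ring is therefore traced back to a pyran ring.
Key disconnection: O1–C2 of the dihydrobenzofuran, leading to a trans-3-hydroxy-4-isovaleryloxy-2,2-dimethylchroman; both ring stereocentres come from one enantioselective epoxidation of 6-acetyl-2,2-dimethyl-2H-chromene and trans opening at benzylic C4.
The chromene comes from 4-hydroxyacetophenone by O-propargylation and thermal Claisen cyclisation; ring order: benzene ring (purchased), pyran ring (step 2), contraction to the dihydrofuran ring (step 5).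
End game: catalyst-controlled reduction of the aryl ketone to the R carbinol, second isovalerylation, oxidation of the isopropenyl methyl group to the enal.

Key step: step 5

Assumption: (R,R)-(salen)MnCl is taken to give the (3R,4R)-epoxide of this 2,2-dimethylchromene and the (R,R)-TsDPEN ruthenium catalyst the R carbinol of this aryl methyl ketone, as is general for these substrate classes; if either sense proves opposite, the enantiomeric catalyst is used.

Step 1
Reactants: 1 4-hydroxyacetophenone; 2 3-chloro-3-methylbut-1-yne
Product: 3 1-[4-(2-methylbut-3-yn-2-yloxy)phenyl]ethanone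
Conditions: K2CO3, KI (cat.), CuI (cat.), acetone, reflux
Reagents that add atoms: none
Why: Williamson-type O-alkylation of the phenoxide with the tertiary propargylic chloride, assisted by CuI and KI, is the standard route to aryl 1,1-dimethylpropargyl ethers and leaves the para-acetyl group untouched.

Step 2
Reactants: 3 1-[4-(2-methylbut-3-yn-2-yloxy)phenyl]ethanone
Product: 6 1-(2,2-dimethyl-2H-chromen-6-yl)ethanone, via ortho-allenylphenol 4 (not isolated), via ortho-quinone methide 5 (not isolated)
Conditions: N,N-diethylaniline, 190 °C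
Reagents that add atoms: none
Why: Aromatic propargyl Claisen rearrangement ([3,3] shift then enolisation to allenylphenol 4), 1,5-hydrogen shift to ortho-quinone methide 5 and oxa-6π electrocyclisation close the pyran ring in one thermal cascade, and since both ortho positions of 3 are equivalent only one chromene can form.

Step 3
Reactants: 6 1-(2,2-dimethyl-2H-chromen-6-yl)ethanone
Product: 7 (3R,4R)-6-acetyl-3,4-epoxy-2,2-dimethylchroman
Conditions: (R,R)-Jacobsen catalyst [(R,R)-N,N'-bis(3,5-di-tert-butylsalicylidene)cyclohexane-1,2-diaminato]MnCl (5 mol %), mCPBA, NMO, CH2Cl2, −78 °C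
Reagents that add atoms: 3-chloroperoxybenzoic acid (mCPBA), OOC(=O)c1cccc(Cl)c1
Why: Jacobsen–Katsuki epoxidation, for which cis-disubstituted aryl-conjugated 2,2-dimethylchromenes are among the best substrates: the oxomanganese salen species of the (R,R)-catalyst transfers oxygen to one alkene face, setting C3 and C4 together as the cis (3R,4R)-epoxide under catalyst control, while the mCPBA/NMO protocol at −78 °C keeps the methyl ketone free of haloform or Baeyer–Villiger side reactions.

Step 4
Reactants: 7 (3R,4R)-6-acetyl-3,4-epoxy-2,2-dimethylchroman; 8 isovaleric acid (3-methylbutanoic acid)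
Product: 9 (3R,4S)-6-acetyl-3-hydroxy-2,2-dimethylchroman-4-yl 3-methylbutanoate
Conditions: 8 (3 equiv), Cs2CO3 (10 mol %), DMF, 70 °C
Reagents that add atoms: none
Why: Base-catalysed SN2 ring opening of the epoxide by the carboxylate formed in the flask: attack is at the benzylic C4 from the face opposite the oxirane oxygen because C3 is neopentylic and shielded by the gem-dimethyl group, so C4 is inverted to S and C3 keeps its R configuration (trans hydroxy ester), and the excess acid protonates the C3 alkoxide at once, which suppresses acyl migration.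

Step 5
Reactants: 9 (3R,4S)-6-acetyl-3-hydroxy-2,2-dimethylchroman-4-yl 3-methylbutanoate
Product: 11 (2R,3S)-5-acetyl-2-(prop-1-en-2-yl)-2,3-dihydrobenzofuran-3-yl 3-methylbutanoate, via chromanyl triflate 10 (not isolated)
Conditions: Tf2O (1.1 equiv), 2,6-di-tert-butyl-4-methylpyridine (2.5 equiv), CH2Cl2, −78 °C → rt
Reagents that add atoms: none
Why: Tf2O and the hindered pyridine convert the equatorial C3 hydroxyl into triflate 10 at −78 °C, and on warming the ring oxygen O1, whose bond to C2 lies antiperiplanar to the C3–OTf bond in the trans-diequatorial half-chair, displaces triflate from the rear while the O1–C(CH3)2 bond breaks, so that charge builds up on the tertiary carbon and is discharged by loss of a methyl proton to give the isopropenyl group. This is a semipinacol-type (Wagner–Meerwein) 1,2-oxygen shift, the known cationic ring contraction of 2,2-dimethylchroman-3-yl sulfonates to 2-isopropenyl-2,3-dihydrobenzofurans. The dihydrofuran ring is closed by formation of the bond from O1 to the former C3 (C2 of the product) in a 3-exo-tet attack through an oxygen-bridged, oxiranium-like transition structure, which makes the net change a six-to-five ring contraction with one new skeletal C–O bond. The new stereocentre, C2 of the dihydrobenzofuran, is set R by stereospecific inversion at the triflate-bearing carbon, so it is controlled by the C3 configuration that came from the epoxidation, and together with the untouched ester-bearing centre it gives the 2,3-trans pair. The step needs migration of O1 to outrun participation of the C4 ester carbonyl, migration of the C4–aryl bond and loss of the ring proton next to the cationic carbon; the substrate secures this because ester participation requires the trans-diaxial conformer, which is destabilised by the 1,3-diaxial clash between the C4 substituent and a C2 methyl group, because only O1 migration leads to a tertiary cation, and because a hindered base removes the exposed methyl proton. Tf2O is kept close to one equivalent at low temperature so that the aryl methyl ketone is not converted into an enol triflate.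

Step 6
Reactants: 11 (2R,3S)-5-acetyl-2-(prop-1-en-2-yl)-2,3-dihydrobenzofuran-3-yl 3-methylbutanoate
Product: 12 (2R,3S)-5-[(1R)-1-hydroxyethyl]-2-(prop-1-en-2-yl)-2,3-dihydrobenzofuran-3-yl 3-methylbutanoate
Conditions: RuCl(p-cymene)[(R,R)-TsDPEN] (1 mol %), HCO2H–Et3N (5:2), CH2Cl2, 30 °C
Reagents that add atoms: none
Why: Noyori asymmetric transfer hydrogenation: the ruthenium hydride of the (R,R)-TsDPEN complex delivers hydride and proton through its six-membered outer-sphere transition state, organised by the CH/π contact between the cymene ligand and the substrate aryl ring, to the ketone face that gives the (R)-1-arylethanol under catalyst control, and the alkene and the ester are not touched.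

Step 7
Reactants: 12 (2R,3S)-5-[(1R)-1-hydroxyethyl]-2-(prop-1-en-2-yl)-2,3-dihydrobenzofuran-3-yl 3-methylbutanoate
Product: 13 (2R,3S)-5-[(1R)-1-(3-methylbutanoyloxy)ethyl]-2-(prop-1-en-2-yl)-2,3-dihydrobenzofuran-3-yl 3-methylbutanoate
Conditions: isovaleric anhydride, Et3N, DMAP (cat.), CH2Cl2, 0 °C → rt
Reagents that add atoms: isovaleric anhydride (3-methylbutanoic anhydride), CC(C)CC(=O)OC(=O)CC(C)C
Why: DMAP-catalysed acyl transfer from the anhydride (nucleophilic catalysis via the N-acylpyridinium ion) esterifies the secondary benzylic hydroxyl without breaking its C–O bond, so the R configuration is retained, and the basic medium avoids ionisation of this para-alkoxybenzylic centre.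

Step 8
Reactants: 13 (2R,3S)-5-[(1R)-1-(3-methylbutanoyloxy)ethyl]-2-(prop-1-en-2-yl)-2,3-dihydrobenzofuran-3-yl 3-methylbutanoate
Product: 14 (2R,3S)-2-(3-hydroxyprop-1-en-2-yl)-5-[(1R)-1-(3-methylbutanoyloxy)ethyl]-2,3-dihydrobenzofuran-3-yl 3-methylbutanoate
Conditions: SeO2 (0.3 equiv), tBuOOH (3 equiv), CH2Cl2, rt
Reagents that add atoms: selenium dioxide, O=[Se]=O; tert-butyl hydroperoxide, CC(C)(C)OO
Why: Riley-type allylic oxidation with catalytic SeO2 and tBuOOH (ene reaction at the terminal alkene carbon followed by [2,3]-sigmatropic shift) hydroxylates the methyl group of the 1,1-disubstituted alkene in preference to the oxygen-bearing C2 methine, a known transformation of 2-isopropenyl-2,3-dihydrobenzofurans, and at room temperature it should spare both benzylic esters and all three stereocentres; any enal formed already is target 15 and is carried into step 9.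

Step 9
Reactants: 14 (2R,3S)-2-(3-hydroxyprop-1-en-2-yl)-5-[(1R)-1-(3-methylbutanoyloxy)ethyl]-2,3-dihydrobenzofuran-3-yl 3-methylbutanoate
Product: 15 (2R,3S)-5-[(1R)-1-(3-methylbutanoyloxy)ethyl]-2-(3-oxoprop-1-en-2-yl)-2,3-dihydrobenzofuran-3-yl 3-methylbutanoate
Conditions: activated MnO2 (excess), CH2Cl2, rt
Reagents that add atoms: none
Why: MnO2 oxidation is selective for allylic alcohols and runs on the solid surface under neutral conditions, so the primary allylic alcohol should be taken to the α-substituted acrolein without migration of the double bond toward C2, loss of the C3 ester or change at any stereocentre.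

Compound list
1 | 4-hydroxyacetophenone | CC(=O)c1ccc(O)cc1 | starting material
2 | 3-chloro-3-methylbut-1-yne | C#CC(C)(C)Cl | starting material
3 | 1-[4-(2-methylbut-3-yn-2-yloxy)phenyl]ethanone | CC(=O)c1ccc(OC(C)(C)C#C)cc1 | intermediate
4 | 1-[4-hydroxy-3-(3-methylbuta-1,2-dien-1-yl)phenyl]ethanone (ortho-allenylphenol) | CC(=O)c1ccc(O)c(C=C=C(C)C)c1 | intermediate (not isolated)
5 | 4-acetyl-6-(3-methylbut-2-en-1-ylidene)cyclohexa-2,4-dien-1-one (ortho-quinone methide, alkene geometry not fixed) | CC(=O)C1=CC(=CC=C(C)C)C(=O)C=C1 | intermediate (not isolated)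
6 | 1-(2,2-dimethyl-2H-chromen-6-yl)ethanone | CC(=O)c1ccc2OC(C)(C)C=Cc2c1 | intermediate
7 | (3R,4R)-6-acetyl-3,4-epoxy-2,2-dimethylchroman | CC1(C)Oc2ccc(C(C)=O)cc2[C@H]2O[C@@H]12 | intermediate
8 | isovaleric acid (3-methylbutanoic acid) | CC(C)CC(=O)O | starting material
9 | (3R,4S)-6-acetyl-3-hydroxy-2,2-dimethylchroman-4-yl 3-methylbutanoate | CC1(C)Oc2ccc(C(C)=O)cc2[C@H](OC(=O)CC(C)C)[C@H]1O | intermediate
10 | (3R,4S)-6-acetyl-2,2-dimethyl-3-(trifluoromethylsulfonyloxy)chroman-4-yl 3-methylbutanoate | CC1(C)Oc2ccc(C(C)=O)cc2[C@H](OC(=O)CC(C)C)[C@H]1OS(=O)(=O)C(F)(F)F | intermediate (not isolated)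
11 | (2R,3S)-5-acetyl-2-(prop-1-en-2-yl)-2,3-dihydrobenzofuran-3-yl 3-methylbutanoate | C=C(C)[C@H]1Oc2ccc(C(C)=O)cc2[C@@H]1OC(=O)CC(C)C | intermediate
12 | (2R,3S)-5-[(1R)-1-hydroxyethyl]-2-(prop-1-en-2-yl)-2,3-dihydrobenzofuran-3-yl 3-methylbutanoate | C=C(C)[C@H]1Oc2ccc([C@@H](C)O)cc2[C@@H]1OC(=O)CC(C)C | intermediate
13 | (2R,3S)-5-[(1R)-1-(3-methylbutanoyloxy)ethyl]-2-(prop-1-en-2-yl)-2,3-dihydrobenzofuran-3-yl 3-methylbutanoate | C=C(C)[C@H]1Oc2ccc([C@@H](C)OC(=O)CC(C)C)cc2[C@@H]1OC(=O)CC(C)C | intermediate
14 | (2R,3S)-2-(3-hydroxyprop-1-en-2-yl)-5-[(1R)-1-(3-methylbutanoyloxy)ethyl]-2,3-dihydrobenzofuran-3-yl 3-methylbutanoate | C=C(CO)[C@H]1Oc2ccc([C@@H](C)OC(=O)CC(C)C)cc2[C@@H]1OC(=O)CC(C)C | intermediate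
15 | (2R,3S)-5-[(1R)-1-(3-methylbutanoyloxy)ethyl]-2-(3-oxoprop-1-en-2-yl)-2,3-dihydrobenzofuran-3-yl 3-methylbutanoate | C=C(C=O)[C@H]1Oc2ccc([C@@H](C)OC(=O)CC(C)C)cc2[C@@H]1OC(=O)CC(C)C | target

Total step count: 9. Longest linear sequence: 9 steps (1 → 15).

The three steps most likely to fail are given in route order; step 5 carries the largest risk.

Step 4. The carboxylate is a weak nucleophile, so the SN2 opening may be slow. At the temperature then needed, ion-pair opening can erode the trans selectivity and the acyl group can migrate from O4 to O3. The fallback forms the C4–O bond with hydroxide and introduces the ester afterwards. It sets out from epoxide 7: KOH in water–dioxane at 60 °C should open the epoxide at C4 with inversion to give (3R,4S)-6-acetyl-2,2-dimethylchroman-3,4-diol F1. Kinetic mono-acylation of the less hindered benzylic C4 hydroxyl (isovaleric anhydride 1.05 equiv, pyridine, CH2Cl2, −20 °C; the C3 hydroxyl is neopentylic) then comes back to the route at 9.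

Step 5. Anchimeric capture of the ionising C3 centre by the C4 ester carbonyl may compete with the 1,2-shift of O1. The fallback keeps the ring contraction but carries a non-participating silyl ether at C4 through it and installs the ester afterwards; it also bypasses step 4.
- It sets out from epoxide 7, hydrolysed as above to (3R,4S)-6-acetyl-2,2-dimethylchroman-3,4-diol F1.
- TBSCl and imidazole in DMF at 0 °C should silylate the benzylic hydroxyl selectively to give 1-[(3R,4S)-4-(tert-butyldimethylsilyloxy)-3-hydroxy-2,2-dimethylchroman-6-yl]ethanone F2.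
- Tf2O and 2,6-di-tert-butyl-4-methylpyridine in CH2Cl2 (−78 °C → rt) form (3R,4S)-6-acetyl-4-(tert-butyldimethylsilyloxy)-2,2-dimethylchroman-3-yl trifluoromethanesulfonate F3 (not isolated), which should contract as in step 5 to 1-[(2R,3S)-3-(tert-butyldimethylsilyloxy)-2-(prop-1-en-2-yl)-2,3-dihydrobenzofuran-5-yl]ethanone F4.
- Bu4NF buffered with AcOH in THF frees 1-[(2R,3S)-3-hydroxy-2-(prop-1-en-2-yl)-2,3-dihydrobenzofuran-5-yl]ethanone F5.
- Acylation of F5 with isovaleric anhydride, Et3N and DMAP comes back to the route at 11.

Step 8. The selenium ene/[2,3] sequence may stall or over-oxidise, and the acidic selenium species may promote elimination of the C3 ester toward the aromatic benzofuran. The fallback replaces oxygen transfer by a halogenation–oxidation sequence and sets out from 13. Selenium-catalysed ene-type allylic chlorination (NCS, PhSeCl cat., CH2Cl2, rt) should give (2R,3S)-2-(3-chloroprop-1-en-2-yl)-5-[(1R)-1-(3-methylbutanoyloxy)ethyl]-2,3-dihydrobenzofuran-3-yl 3-methylbutanoate F6. Amine N-oxide oxidation of the allylic chloride (Me3NO, NaI cat., NaHCO3, DMSO, rt; Ganem-type variant of the Kornblum oxidation) then gives the enal directly and comes back to the route at 15, bypassing 14.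

Further compounds
F1 | step 4 | (3R,4S)-6-acetyl-2,2-dimethylchroman-3,4-diol | CC1(C)Oc2ccc(C(C)=O)cc2[C@H](O)[C@H]1O
F2 | step 5 | 1-[(3R,4S)-4-(tert-butyldimethylsilyloxy)-3-hydroxy-2,2-dimethylchroman-6-yl]ethanone | CC1(C)Oc2ccc(C(C)=O)cc2[C@H](O[Si](C)(C)C(C)(C)C)[C@H]1O
F3 | step 5 | (3R,4S)-6-acetyl-4-(tert-butyldimethylsilyloxy)-2,2-dimethylchroman-3-yl trifluoromethanesulfonate | CC1(C)Oc2ccc(C(C)=O)cc2[C@H](O[Si](C)(C)C(C)(C)C)[C@H]1OS(=O)(=O)C(F)(F)F
F4 | step 5 | 1-[(2R,3S)-3-(tert-butyldimethylsilyloxy)-2-(prop-1-en-2-yl)-2,3-dihydrobenzofuran-5-yl]ethanone | C=C(C)[C@H]1Oc2ccc(C(C)=O)cc2[C@@H]1O[Si](C)(C)C(C)(C)C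
F5 | step 5 | 1-[(2R,3S)-3-hydroxy-2-(prop-1-en-2-yl)-2,3-dihydrobenzofuran-5-yl]ethanone | C=C(C)[C@H]1Oc2ccc(C(C)=O)cc2[C@@H]1O
F6 | step 8 | (2R,3S)-2-(3-chloroprop-1-en-2-yl)-5-[(1R)-1-(3-methylbutanoyloxy)ethyl]-2,3-dihydrobenzofuran-3-yl 3-methylbutanoate | C=C(CCl)[C@H]1Oc2ccc([C@@H](C)OC(=O)CC(C)C)cc2[C@@H]1OC(=O)CC(C)C
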